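Assumptions: amide 2 is taken to be a commercial reagent. Flavone numbering (O1, C2, C3, C4, C4a, C5 to C8, C8a; ring B on C2) is used for the corresponding atoms of the open-chain intermediates as well. The quinone oxygens formed in step 3 are taken to come from water, as is accepted for oxidative demethylation by tetravalent cerium.

## Analysis of the target

Target 11 is a flavone: a benzo ring A fused to a 4-pyranone ring C (chromen-4-one), with a 2-methoxyphenyl ring B on C2. It has no stereocentre, so every difficulty is one of regiochemistry and oxidation level. Ring A is substituted everywhere except C6: a hydroxyl on C5, methoxyls on C7 and C8, the ring oxygen O1 on C8a and the C4 carbonyl carbon on C4a; ring C carries an enol-ether methoxyl on C3. The 5-hydroxyl is hydrogen-bonded to the C4 carbonyl, which makes it slow to alkylate, while a 5-methoxyl (and, less so, the 3-methoxyl) is the first to fall to Lewis acids. Ring A is electron-rich and easily oxidised, and 5-hydroxyflavones oxygenated on C7 and C8 can scramble to the 5,6,7 pattern by ring opening and reclosure in hot strong acid. The hard point is that C4a sits between two oxygen-bearing carbons, C5 and C8a: a conventional closure of ring C must free the oxygen on C8a while that on C5 stays masked, and must later unmask C5 alone among five methoxyls. The strategy rests on the para relationship of the oxygens on C5 and C8: at the 5,8-quinone level C8a is the β-carbon of both the C5 and the C4 carbonyl and still carries a methoxyl, so it can accept O1 as an electrophile, and after reduction the hydroxyls on C5 and C8 are told apart by chelation alone.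

## Retrosynthetic reasoning

From 11 to 10. The last bond cut is the O–CH3 bond at C8. In 10 the hydroxyl on C5 is tied into a six-membered hydrogen bond with the C4 carbonyl, while the one on C8 is an ordinary, if crowded, phenol. Cutting here means the free 5-hydroxyl of 11 never has to be uncovered by a selective demethylation; the forward step only has to deliver one methyl group to the unchelated oxygen.

From 10 to 9. Hydroquinone 10 is the two-electron reduction product of quinone 9. No skeletal bond is cut; the redox change leads back to the oxidation level at which C8a is electrophilic. The forward step must reduce the quinone without touching the pyranone.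

From 9 to 7, through 8. The bond cut is O1–C8a. The usual cut for a flavone, O1–C2, calls for a free phenol on C8a and so for a choice between the two oxygens ortho to C4a. Cutting O1–C8a reverses the roles: the oxygen comes from the enol of the 1,3-diketone, and C8a is the acceptor, activated in quinone 8 by the C5 and C4 carbonyls and carrying its methoxyl as leaving group. Quinone 8 is 7 with the two para-related methyl ethers on O5 and O8 removed oxidatively. The gain is that ring A is carried as a fully methylated aryl group, with no protecting-group distinction, up to the step that closes ring C. The forward reaction has to oxidise ring A only, at its one para-dioxygenated pair, and then let the enol oxygen reach C8a.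

From 7 to 4 and 5, through 6. The bond cut is C2–C3, between the methoxy-bearing carbon and the carbonyl carbon attached to ring B. Ketone 4 has a single enolisable position, so enolate 6 forms without regiochemical choice, and 5 is an unhindered aroyl chloride. The other cut, C3–C4, would need an acyl donor whose carbonyl is shielded by two ortho methoxyls. The forward reaction has to place the aroyl group on carbon and not on the enolate oxygen.

From 4 to 1 and 2, through 3. The bond cut is C4–C4a, between the carbonyl carbon and ring A. Ether 1 has two equivalent ring hydrogens, each between two methoxyls, so deprotonation can give only aryllithium 3, and amide 2 hands over the methoxyacetyl group and stops at the ketone. A Lewis-acid acylation of 1 was set aside for two reasons: α-alkoxy acylium ions readily lose their carbonyl group and then alkylate the ring, and strong Lewis acids strip the methoxyl next to a new aryl ketone, which would destroy the all-methylated pattern the oxidation relies on.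

## Alternatives that were turned down

Alternative 1: The disconnection removes the C2–C1' bond and the C3–O bond from an intact chromone, 5,7,8-trimethoxychromen-4-one (A2). In the forward step 2-methoxyphenylmagnesium bromide (A3) adds to C2 of A2 under CuBr·SMe2 catalysis with Me3SiCl, and the silyl enol ether is oxidised in the same flask with dimethyldioxirane to racemic trans-3-hydroxy-5,7,8-trimethoxy-2-(2-methoxyphenyl)chroman-4-one (A1).
- For: it is convergent, both bond formations are of known types, the trans relationship follows from oxidation anti to the new aryl group, and silyl trapping keeps the enolate from ejecting the ring A phenoxide.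
- Against: A1 is at the wrong oxidation level. The C2–C3 bond must still be dehydrogenated, the 3-hydroxyl methylated and the 5-methoxyl cleaved selectively beside those on C3, C7, C8 and C2'; the two stereocentres of A1 are erased again. C2 of A2 is a vinylogous ester carbon and A3 is ortho-substituted, so the addition is not an easy one. A2 itself needs a ring A ketone with one free ortho hydroxyl, which brings back the differentiation of the two ortho oxygens.
- Comparison: on precedent this alternative is stronger, since no step lacks close analogy. The chosen route is about three steps shorter, makes no unneeded stereocentre and obtains the free 5-hydroxyl from a redox step; it pays with one untested ring closure.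

Alternative 2: Here ring A is made last. The C4a–C5 bond is cut, and behind it the C8–C8a bond, leading to a squarate-derived cyclobutenone that carries the complete ring C: 4-hydroxy-3-methoxy-4-[5-methoxy-6-(2-methoxyphenyl)-4-oxopyran-2-yl]cyclobut-2-en-1-one (A5). Heated in toluene, A5 should open to a dienylketene whose ketene carbon closes onto the free CH of the pyranone (the future C4a); tautomerisation gives 5,8-dihydroxy-3,7-dimethoxy-2-(2-methoxyphenyl)chromen-4-one (A4). A4 has the same structure as 10, so this alternative would join the chosen route before its last step.
- For: the ring A pattern is written into the four-membered ring, no oxidant is needed, and the thermal step is neutral.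
- Against: A5 needs a 2-aryl-3-methoxy-4-pyranone that can be metalated at C6 beside its own carbonyl, and an unsymmetrical cyclobutenedione that must be attacked at one carbonyl only. The electrocyclisation onto a pyranone double bond has only the aryl and simple heteroaryl cases as analogy. By a fair count it takes eight to ten steps to reach A4, the compound the chosen route reaches as 10 in four.
- Comparison: it is equal in the final stage, since A4 and 10 are one compound and both routes end with the same monomethylation, and it is stronger in that nothing enolisable meets an oxidant. The chosen route offers bulk aromatic starting materials and a much shorter path to the same hydroquinone.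

Alternative 3: The cut goes through C3–C4 and O1–C2, giving 2-hydroxy-3,4,6-trimethoxybenzaldehyde (A7) and the ynol ether 1-methoxy-2-(methoxyethynyl)benzene (A8). With [Cp*RhCl2]2 and Cu(OAc)2 the aldehyde C–H bond of A7 is activated, the alkyne A8 inserts into the acyl–rhodium bond and C–O reductive elimination closes ring C, giving 3,5,7,8-tetramethoxy-2-(2-methoxyphenyl)chromen-4-one (A6).
- For: it is the most convergent of all, forming two bonds and ring C at the right oxidation level in one catalytic step; salicylaldehyde–alkyne annulation to chromones is an established reaction type.
- Against: the orientation of the alkyne decides whether the methoxyl ends on C3 or C2, and for a strongly polarised ynol ether it is not secured that the acyl group goes to the oxygen-bearing carbon. A8 is hydrolytically labile and takes several steps to make. A7 again needs one of the two ortho oxygens of ring A free. A6 is the pentamethyl ether, so the route ends with a selective cleavage of the 5-methoxyl.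
- Comparison: in convergence and directness of ring closure it is stronger. The chosen route gives a ring C regiochemistry fixed by connectivity (the carbon bonded to ring B can only become C2), robust cheap building blocks, and a free 5-hydroxyl without a demethylation.

Key step: step 3

## Route

Step 1
Reactants: 1 1,2,3,5-tetramethoxybenzene; 2 N,2-dimethoxy-N-methylacetamide
Product: 4 2-methoxy-1-(2,3,4,6-tetramethoxyphenyl)ethanone, via aryllithium 3 (not isolated)
Conditions: n-BuLi, TMEDA, THF, 0 °C; then 2, −78 °C → 0 °C; 1 M aq. HCl, 0 °C
Reagents that add atoms: none
Why: Directed ortho-metalation followed by Weinreb ketone synthesis: the two ring hydrogens of 1 are equivalent and each lies between two methoxyls, so only aryllithium 3 can form, and its adduct with amide 2 is a chelated tetrahedral species that collapses to ketone 4 only on work-up, so no tertiary alcohol should arise.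

Step 2
Reactants: 4 2-methoxy-1-(2,3,4,6-tetramethoxyphenyl)ethanone; 5 2-methoxybenzoyl chloride
Product: 7 2-methoxy-3-(2-methoxyphenyl)-1-(2,3,4,6-tetramethoxyphenyl)propane-1,3-dione, via lithium enolate 6 (not isolated)
Conditions: LiN(SiMe3)2 (2.2 equiv), THF/toluene, −78 °C; then 5, −78 → 0 °C; aq. HCl
Reagents that add atoms: none
Why: Claisen-type C-acylation of a ketone lithium enolate with an aroyl chloride; 4 can enolise only at the methoxymethyl carbon, the aggregated lithium enolate should react at carbon, and the second equivalent of base removes the acidic methine proton of 7 as it forms, which stops a second acylation. The new stereocentre is not controlled and does not matter, since 7 is racemic and enolisable.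

Step 3
Reactants: 7 2-methoxy-3-(2-methoxyphenyl)-1-(2,3,4,6-tetramethoxyphenyl)propane-1,3-dione
Product: 9 3,7-dimethoxy-2-(2-methoxyphenyl)chromene-4,5,8-trione, via acylquinone 8 (not isolated)
Conditions: (NH4)2Ce(NO3)6 (2.5 equiv), MeCN/H2O (2:1), 0 °C → rt
Reagents that add atoms: water, O
Why: Proposed new method: two successive one-electron oxidations by tetravalent cerium, each followed by ipso attack of water at C5 or C8 and loss of methanol, should convert ring A of 7 into acylquinone 8, which is the known oxidative demethylation of para-dimethoxyarenes. In 8 the carbon C8a carries a methoxyl and is the β-carbon of two enone systems (C8a=C4a–C5=O and C8a=C4a–C4=O), so the enol oxygen on C2 of the side chain should add to it in a 6-endo-trig conjugate addition, and loss of methanol from the adduct restores the C4a=C8a double bond and closes ring C as a 4-pyranone. The closest known reaction types are the cerium-mediated oxidation of 2-acyl-1,4-dimethoxyarenes to acylquinones and the addition–elimination of oxygen and nitrogen nucleophiles at the methoxyl-bearing carbon of 2-acyl-3-methoxy-1,4-benzoquinones; their use as a flavone ring closure with a diketone enol as nucleophile is not known. No stereocentre is formed, and the one in 7 disappears on enolisation. The step needs site selectivity, which the substrate secures: C5 and C8 carry the only para-related pair of methoxyls on ring A, so only one para-quinone can arise, and only C8a can be reached by the enol oxygen through a six-membered transition state, the other vinylogous ester carbon C7 being remote. It also needs chemoselectivity for the arene over the enolisable 1,3-dicarbonyl, which is helped by the α-methoxy diketone being mainly in its keto form and by the tetraoxygenated ring being the most electron-rich π system present. If water adds to C8a first, the resulting hydroxyquinone can still close onto the C2 carbonyl by ordinary acid-catalysed cyclodehydration, so that path should lead to the same product 9.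

Step 4
Reactants: 9 3,7-dimethoxy-2-(2-methoxyphenyl)chromene-4,5,8-trione
Product: 10 5,8-dihydroxy-3,7-dimethoxy-2-(2-methoxyphenyl)chromen-4-one
Conditions: Na2S2O4, EtOAc/H2O, rt, Ar
Reagents that add atoms: none
Why: Two-electron reduction of a para-quinone to its hydroquinone by dithionite; the 4-pyranone and the methoxyls are inert to this reductant, and the product is handled under argon because 5,8-dihydroxyflavones re-oxidise in air.

Step 5
Reactants: 10 5,8-dihydroxy-3,7-dimethoxy-2-(2-methoxyphenyl)chromen-4-one
Product: 11 5-hydroxy-3,7,8-trimethoxy-2-(2-methoxyphenyl)chromen-4-one
Conditions: Me2SO4 (1.05 equiv), K2CO3, acetone, reflux, Ar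
Reagents that add atoms: dimethyl sulfate, COS(=O)(=O)OC
Why: Williamson O-methylation (SN2 at methyl); the 5-hydroxyl is held in a hydrogen bond to the C4 carbonyl and is much less readily deprotonated and alkylated than the 8-hydroxyl, so one equivalent of the methylating agent should go to O8 only.

## Compound list

1 | 1,2,3,5-tetramethoxybenzene | COc1cc(OC)c(OC)c(OC)c1 | starting material
2 | N,2-dimethoxy-N-methylacetamide | COCC(=O)N(C)OC | starting material
3 | (2,3,4,6-tetramethoxyphenyl)lithium, not isolated | [Li]c1c(OC)cc(OC)c(OC)c1OC | intermediate
4 | 2-methoxy-1-(2,3,4,6-tetramethoxyphenyl)ethanone | COCC(=O)c1c(OC)cc(OC)c(OC)c1OC | intermediate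
5 | 2-methoxybenzoyl chloride | COc1ccccc1C(Cl)=O | starting material
6 | lithium (Z)-2-methoxy-1-(2,3,4,6-tetramethoxyphenyl)ethenolate, not isolated | [Li]O/C(=C\OC)c1c(OC)cc(OC)c(OC)c1OC | intermediate
7 | 2-methoxy-3-(2-methoxyphenyl)-1-(2,3,4,6-tetramethoxyphenyl)propane-1,3-dione, racemic and enolisable | COc1ccccc1C(=O)C(OC)C(=O)c1c(OC)cc(OC)c(OC)c1OC | intermediate
8 | 1-(2,4-dimethoxy-3,6-dioxocyclohexa-1,4-dien-1-yl)-2-methoxy-3-(2-methoxyphenyl)propane-1,3-dione, racemic, not isolated | COc1ccccc1C(=O)C(OC)C(=O)C1=C(OC)C(=O)C(OC)=CC1=O | intermediate
9 | 3,7-dimethoxy-2-(2-methoxyphenyl)chromene-4,5,8-trione | COc1ccccc1C1=C(OC)C(=O)C2=C(O1)C(=O)C(OC)=CC2=O | intermediate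
10 | 5,8-dihydroxy-3,7-dimethoxy-2-(2-methoxyphenyl)chromen-4-one | COc1ccccc1-c1oc2c(O)c(OC)cc(O)c2c(=O)c1OC | intermediate
11 | 5-hydroxy-3,7,8-trimethoxy-2-(2-methoxyphenyl)chromen-4-one (5-hydroxy-3,7,8,2'-tetramethoxyflavone) | COc1ccccc1-c1oc2c(OC)c(OC)cc(O)c2c(=O)c1OC | target

## Step count and least certain steps

Total step count: 5. Longest linear sequence: 5 steps (1 → 4 → 7 → 9 → 10 → 11).

Step 3 (key step, proposed new method). Three things may go wrong.
- One-electron oxidation of the 1,3-dicarbonyl enol by tetravalent cerium may compete with oxidation of ring A, leading to radical coupling or cleavage of the side chain.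
- Water may attack the arene radical cation at the unsubstituted C6 instead of ipso at C5 and C8, which would lead to a different quinone.
- The reaction may stall at the open quinone 8 if enolisation is slow.

Buffering with NaOAc/AcOH after the oxidation, or replacing the oxidant by AgO (divalent silver oxide) in dilute HNO3, are changes of conditions only. The fallback uses known chemistry and leaves the quinone idea. It sets out from ketone 4: BCl3 in CH2Cl2 at −78 → 0 °C cleaves a methoxyl ortho to the carbonyl, the doubly flanked one on the future C8a being expected to go first, to give 1-(2-hydroxy-3,4,6-trimethoxyphenyl)-2-methoxyethanone (F1). The dianion of F1, formed with three equivalents of LiN(SiMe3)2, is aroylated with 5 to 1-(2-hydroxy-3,4,6-trimethoxyphenyl)-2-methoxy-3-(2-methoxyphenyl)propane-1,3-dione (F2); any aryl ester formed is carried to the same diketone by a Baker–Venkataraman acyl shift. H2SO4 in AcOH cyclodehydrates F2 to 3,5,7,8-tetramethoxy-2-(2-methoxyphenyl)chromen-4-one (F3). BCl3 (or AlCl3 in MeCN) then removes the chelation-activated 5-methyl group of F3. The fallback comes back to the route at 11 in the same number of steps from 4. Its price is that the choice between the two ortho methoxyls returns at the first demethylation, where F1 must form in preference to its isomer, and the aliphatic methoxyl next to the ketone must survive the boron reagent.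

Step 2. The acyl chloride may react at the oxygen terminus of enolate 6 and give an enol ester, since the carbon terminus is flanked by a methoxyl and a di-ortho-substituted aryl ketone. The fallback sets out from 4: enolate 6 is added at −78 °C to commercial 2-methoxybenzaldehyde (COc1ccccc1C=O), an aldol addition in which reaction at oxygen is not productive, to give 3-hydroxy-2-methoxy-3-(2-methoxyphenyl)-1-(2,3,4,6-tetramethoxyphenyl)propan-1-one (F4) as a mixture of diastereomers. Both diastereomers of F4 are carried on together. Oxidation of the secondary alcohol of F4 with Dess–Martin periodinane in CH2Cl2 brings the sequence back at 7, at the cost of one step.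

Step 5. Methylation may run on to the chelated 5-hydroxyl, or hydroquinone 10 may be re-oxidised by air in the basic medium to quinone 9. Any 9 formed can be sent through step 4 again. The fallback sets out from 10: exhaustive methylation with excess Me2SO4 and K2CO3 in refluxing acetone gives 3,5,7,8-tetramethoxy-2-(2-methoxyphenyl)chromen-4-one (F5). F5 has the same structure as F3. BCl3 in CH2Cl2 at −78 → 0 °C then cleaves only the 5-methoxyl of F5, which is activated by chelation to the C4 carbonyl, and the sequence comes back at 11.

Step 1. The hindered and strongly basic aryllithium 3 may act as a base towards amide 2, by deprotonation at its activated methylene or by elimination across the N–O bond, so that 1 is returned on work-up. The fallback sets out from 3: transmetalation with ZnCl2 in THF gives chlorido(2,3,4,6-tetramethoxyphenyl)zinc (F6). F6 is coupled with methoxyacetyl chloride (COCC(Cl)=O) under Pd(PPh3)4 catalysis (zerovalent palladium) at room temperature, a Negishi-type ketone synthesis in which no free acylium ion is formed. The sequence comes back at 4.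

## Further compounds

F1 | step 3 | 1-(2-hydroxy-3,4,6-trimethoxyphenyl)-2-methoxyethanone | COCC(=O)c1c(O)c(OC)c(OC)cc1OC
F2 | step 3 | 1-(2-hydroxy-3,4,6-trimethoxyphenyl)-2-methoxy-3-(2-methoxyphenyl)propane-1,3-dione, racemic | COc1ccccc1C(=O)C(OC)C(=O)c1c(O)c(OC)c(OC)cc1OC
F3 | step 3 | 3,5,7,8-tetramethoxy-2-(2-methoxyphenyl)chromen-4-one | COc1ccccc1-c1oc2c(OC)c(OC)cc(OC)c2c(=O)c1OC
F4 | step 2 | 3-hydroxy-2-methoxy-3-(2-methoxyphenyl)-1-(2,3,4,6-tetramethoxyphenyl)propan-1-one, racemic mixture of diastereomers | COc1ccccc1C(O)C(OC)C(=O)c1c(OC)cc(OC)c(OC)c1OC
F5 | step 5 | 3,5,7,8-tetramethoxy-2-(2-methoxyphenyl)chromen-4-one | COc1ccccc1-c1oc2c(OC)c(OC)cc(OC)c2c(=O)c1OC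
F6 | step 1 | chlorido(2,3,4,6-tetramethoxyphenyl)zinc | COc1cc(OC)c(OC)c(OC)c1[Zn]Cl
A1 | alternative 1 | trans-3-hydroxy-5,7,8-trimethoxy-2-(2-methoxyphenyl)chroman-4-one, racemic, drawn as (2R,3R) | COc1ccccc1[C@@H]1[C@@H](O)C(=O)c2c(OC)cc(OC)c(OC)c2O1
A2 | alternative 1 | 5,7,8-trimethoxychromen-4-one | O=c1ccoc2c1c(OC)cc(OC)c2OC
A3 | alternative 1 | 2-methoxyphenylmagnesium bromide | COc1ccccc1[Mg]Br
A4 | alternative 2 | 5,8-dihydroxy-3,7-dimethoxy-2-(2-methoxyphenyl)chromen-4-one | COc1ccccc1-c1oc2c(O)c(OC)cc(O)c2c(=O)c1OC
A5 | alternative 2 | 4-hydroxy-3-methoxy-4-[5-methoxy-6-(2-methoxyphenyl)-4-oxopyran-2-yl]cyclobut-2-en-1-one, racemic | COC1=CC(=O)C1(O)c1cc(=O)c(OC)c(-c2ccccc2OC)o1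
A6 | alternative 3 | 3,5,7,8-tetramethoxy-2-(2-methoxyphenyl)chromen-4-one | COc1ccccc1-c1oc2c(OC)c(OC)cc(OC)c2c(=O)c1OC
A7 | alternative 3 | 2-hydroxy-3,4,6-trimethoxybenzaldehyde | O=Cc1c(O)c(OC)c(OC)cc1OC
A8 | alternative 3 | 1-methoxy-2-(methoxyethynyl)benzene | COC#Cc1ccccc1OC
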